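**Retrosynthetic overview**
1. Feature: the chain C7(OH)–C8(OAr)–C9H2OH links ring A (4-hydroxy-3-methoxyphenyl, on C7) to ring B (4-acetyl-2,6-dimethoxyphenyl, on O8). O7 and O9 stand 1,3 across C8, so a silicon atom carried by O9 can reach C7 through the five-membered ring O9–Si–C7–C8–C9.
2. Key disconnection: C7–OH goes back to C7–Si (oxidation with retention). The C7–Si and C8–H bonds go back to an achiral (Z)-C7=C8 aryl enol ether carrying O9–SiHPh2. A chiral rhodium diphosphine picks the face, and syn addition to the (Z)-alkene gives erythro.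
3. The enol ether comes from a (Z)-2-aryloxyacrylate, made by aldol/E1cB union (C7–C8) of a ring B aryloxyacetate with O-benzylvanillin. The O8–C8 bond comes from acetosyringone and ethyl bromoacetate.
4. Rings: A and B are bought. The dioxolane masking the ring B ketone is formed first (step 2) and the 1,2-oxasilolane second (step 7). The oxasilolane is opened in step 8 and the dioxolane in step 9.
5. Protection: benzyl on the ring A phenol is removed last. The ketal shields the ketone from base, hydride and Si–H, and it keeps the ring B phenoxide a poor leaving group.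

Key step: step 7

Assumption: the sense of induction of BINAP on this new alkene class cannot be predicted safely, so whichever ligand enantiomer delivers the drawn product in a pilot run is used.

**Step 1**
Reactants: 1 acetosyringone; 2 ethyl bromoacetate
Product: 3 ethyl 2-(4-acetyl-2,6-dimethoxyphenoxy)acetate
Conditions: K2CO3, acetone, reflux
Reagents that add atoms: none
Why: Williamson ether synthesis, in which the acidic para-acyl phenoxide displaces bromide from the unhindered α-halo ester by SN2, and capping the phenol first removes the vinylogous-acid character that would make ketalisation of 1 itself sluggish.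

**Step 2**
Reactants: 3 ethyl 2-(4-acetyl-2,6-dimethoxyphenoxy)acetate
Product: 4 ethyl 2-[2,6-dimethoxy-4-(2-methyl-1,3-dioxolan-2-yl)phenoxy]acetate
Conditions: Me3SiOCH2CH2OSiMe3, Me3SiOTf (5 mol %), CH2Cl2, −78 to 0 °C; pyridine quench
Reagents that add atoms: 1,2-bis(trimethylsilyloxy)ethane, C[Si](C)(C)OCCO[Si](C)(C)C
Why: Aprotic silyl-triflate-catalysed ketalisation (Noyori conditions) is driven by formation of hexamethyldisiloxane and, with no free diol or water present, leaves the ethyl ester alone while masking the enolisable and reducible methyl ketone.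

**Step 3**
Reactants: 4 ethyl 2-[2,6-dimethoxy-4-(2-methyl-1,3-dioxolan-2-yl)phenoxy]acetate; 5 4-(benzyloxy)-3-methoxybenzaldehyde (O-benzylvanillin)
Product: 8 ethyl 3-acetoxy-3-[4-(benzyloxy)-3-methoxyphenyl]-2-[2,6-dimethoxy-4-(2-methyl-1,3-dioxolan-2-yl)phenoxy]propanoate (racemic mixture of both diastereomers), via lithium enolate 6 (not isolated), via lithium aldolate 7 (not isolated)
Conditions: LiN(iPr)2 (LDA, commercial solution), THF, −78 °C; then 5; then Ac2O, −78 °C to rt
Reagents that add atoms: acetic anhydride, CC(=O)OC(C)=O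
Why: Lithium-enolate aldol addition of an aryloxyacetate to a non-enolisable aromatic aldehyde, the standard entry to arylglycerol β-aryl ethers, with O-acetylation of the aldolate in the same flask to block retro-aldol cleavage; the two stereocentres form unselectively and are both erased in step 4.

**Step 4**
Reactants: 8 ethyl 3-acetoxy-3-[4-(benzyloxy)-3-methoxyphenyl]-2-[2,6-dimethoxy-4-(2-methyl-1,3-dioxolan-2-yl)phenoxy]propanoate
Product: 9 ethyl (Z)-3-[4-(benzyloxy)-3-methoxyphenyl]-2-[2,6-dimethoxy-4-(2-methyl-1,3-dioxolan-2-yl)phenoxy]prop-2-enoate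
Conditions: DBU, THF, rt to 50 °C; chromatography or crystallisation to a single geometric isomer
Reagents that add atoms: none
Why: E1cB elimination of acetate through the ester enolate is not stereospecific, so both diastereomers of 8 should converge on the more stable (Z)-acrylate (ring A trans to the ester and fully conjugated), and the minor (E)-isomer is removed because alkene geometry later becomes relative configuration.

**Step 5**
Reactants: 9 ethyl (Z)-3-[4-(benzyloxy)-3-methoxyphenyl]-2-[2,6-dimethoxy-4-(2-methyl-1,3-dioxolan-2-yl)phenoxy]prop-2-enoate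
Product: 10 (Z)-3-[4-(benzyloxy)-3-methoxyphenyl]-2-[2,6-dimethoxy-4-(2-methyl-1,3-dioxolan-2-yl)phenoxy]prop-2-en-1-ol
Conditions: iBu2AlH (2.5 equiv), CH2Cl2, −78 °C; aq potassium sodium tartrate
Reagents that add atoms: none
Why: 1,2-Reduction of an α,β-unsaturated ester with iBu2AlH at low temperature gives the allylic alcohol without changing alkene geometry, ketal or benzyl ether, and the non-acidic tartrate work-up spares the acid-labile aryl enol ether.

**Step 6**
Reactants: 10 (Z)-3-[4-(benzyloxy)-3-methoxyphenyl]-2-[2,6-dimethoxy-4-(2-methyl-1,3-dioxolan-2-yl)phenoxy]prop-2-en-1-ol; 11 chlorodiphenylsilane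
Product: 12 (Z)-3-[4-(benzyloxy)-3-methoxyphenyl]-2-[2,6-dimethoxy-4-(2-methyl-1,3-dioxolan-2-yl)phenoxy]prop-2-en-1-yl diphenylsilyl ether (O9–SiHPh2)
Conditions: Et3N, CH2Cl2, 0 °C; dilute with dry Et2O, filter under Ar, concentrate; used without chromatography
Reagents that add atoms: none
Why: O-Silylation of a primary alcohol with a chlorosilane and amine base (substitution at silicon) is fast and leaves Si–H intact, and the non-aqueous removal of the ammonium salt avoids hydrolysis of the labile ether and keeps chloride away from the cationic catalyst of step 7.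

**Step 7**
Reactants: 12 (Z)-3-[4-(benzyloxy)-3-methoxyphenyl]-2-[2,6-dimethoxy-4-(2-methyl-1,3-dioxolan-2-yl)phenoxy]prop-2-en-1-yl diphenylsilyl ether
Product: 13 (3R,4S)-3-[4-(benzyloxy)-3-methoxyphenyl]-4-[2,6-dimethoxy-4-(2-methyl-1,3-dioxolan-2-yl)phenoxy]-2,2-diphenyl-1,2-oxasilolane (3,4-trans)
Conditions: [Rh(cod)2]BF4 (5 mol %), BINAP (5.5 mol %, the enantiomer that gives (3R,4S)-13), H2 pre-activation then Ar, dry degassed acetone, 25 °C
Reagents that add atoms: none
Why: Proposed new method: oxidative addition of the tethered Si–H bond to solvated [Rh(BINAP)]+ raises monovalent rhodium to trivalent rhodium, the alkene held close by the O9 tether coordinates and undergoes migratory insertion, and reductive elimination ends the cycle; since every bond is made from the metal-bound side, Si (to C7) and H (to C8) arrive suprafacially whichever of Rh–H or Rh–Si inserts first. The closest known reaction types are the rhodium–diphosphine-catalysed enantioselective intramolecular hydrosilylation of (E)-cinnamyl-type silyl ethers and the non-asymmetric 5-endo hydrosilylation of 2-alkoxyallyl silyl ethers with a terminal methylene; their combination on a trisubstituted 2-aryloxy-3-aryl alkene has not been shown. The one ring formed, the 1,2-oxasilolane O9–Si–C7–C8–C9, closes in the 5-endo mode through the C7–Si bond, because 4-exo delivery to the fully substituted C8 would give a strained oxasiletane and would oppose the enol-ether polarisation (C7 nucleophilic toward silicon, C8 hydride-accepting). C7 (R) is controlled by the ligand, which must direct the metal to the Re face at C7, and C8 (S) is then tied to C7 because both new bonds form on one face of an alkene of single (Z) geometry, which places ring A and the aryloxy group trans on the new ring and corresponds to erythro after oxidation. The step needs face selectivity, preservation of alkene geometry before productive insertion and no loss of aryloxide; ring A trans to C9 reproduces the substitution pattern of the cinnamyl substrates that respond well to this catalyst, and the ketal both removes a ketone that Si–H could reduce and keeps ring B electron-rich so that its phenoxide leaves poorly.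

**Step 8**
Reactants: 13 (3R,4S)-3-[4-(benzyloxy)-3-methoxyphenyl]-4-[2,6-dimethoxy-4-(2-methyl-1,3-dioxolan-2-yl)phenoxy]-2,2-diphenyl-1,2-oxasilolane
Product: 14 (1R,2S)-1-[4-(benzyloxy)-3-methoxyphenyl]-2-[2,6-dimethoxy-4-(2-methyl-1,3-dioxolan-2-yl)phenoxy]propane-1,3-diol (erythro)
Conditions: 30% aq H2O2, KHCO3, THF/MeOH, 25–40 °C; aq Na2S2O3, then dilute aq NaOH wash
Reagents that add atoms: hydrogen peroxide, OO
Why: Tamao oxidation, in which hydroperoxide adds to the alkoxy-activated silicon and C7 migrates from Si to O with retention so that C7 stays (R), the Si–O9 bond is solvolysed and the Si-phenyl groups leave as phenol, the bicarbonate-buffered fluoride-free medium being chosen to hold back Peterson-type loss of the β-aryloxide.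

**Step 9**
Reactants: 14 (1R,2S)-1-[4-(benzyloxy)-3-methoxyphenyl]-2-[2,6-dimethoxy-4-(2-methyl-1,3-dioxolan-2-yl)phenoxy]propane-1,3-diol
Product: 15 1-(4-{[(1R,2S)-1-[4-(benzyloxy)-3-methoxyphenyl]-1,3-dihydroxypropan-2-yl]oxy}-3,5-dimethoxyphenyl)ethan-1-one
Conditions: 0.5 M aq HCl, THF, 0 °C to rt; aq NaHCO3
Reagents that add atoms: water, O
Why: Acid-catalysed ketal hydrolysis runs through an oxocarbenium ion stabilised by ring B and is far faster than ionisation of the C7 benzylic alcohol, which the neighbouring electron-withdrawing aryloxy group retards, so C7 and C8 should stay untouched.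

**Step 10**
Reactants: 15 1-(4-{[(1R,2S)-1-[4-(benzyloxy)-3-methoxyphenyl]-1,3-dihydroxypropan-2-yl]oxy}-3,5-dimethoxyphenyl)ethan-1-one
Product: 16 1-(4-{[(1R,2S)-1,3-dihydroxy-1-(4-hydroxy-3-methoxyphenyl)propan-2-yl]oxy}-3,5-dimethoxyphenyl)ethan-1-one (target, 7R,8S, erythro)
Conditions: H2 (1 atm), Pd/C (10 wt %), EtOAc, rt; stopped after uptake of one equivalent
Reagents that add atoms: none
Why: Catalytic hydrogenolysis of an aryl benzyl ether over Pd/C under neutral conditions is much faster than reduction of the electron-rich aryl ketone or cleavage of the secondary benzylic C7–OH, and no stereocentre takes part.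

**Compound list**
1 | acetosyringone | CC(=O)c1cc(OC)c(O)c(OC)c1 | starting material
2 | ethyl bromoacetate | CCOC(=O)CBr | starting material
3 | ethyl 2-(4-acetyl-2,6-dimethoxyphenoxy)acetate | CCOC(=O)COc1c(OC)cc(C(C)=O)cc1OC | intermediate
4 | ethyl 2-[2,6-dimethoxy-4-(2-methyl-1,3-dioxolan-2-yl)phenoxy]acetate | CCOC(=O)COc1c(OC)cc(C2(C)OCCO2)cc1OC | intermediate
5 | 4-(benzyloxy)-3-methoxybenzaldehyde (O-benzylvanillin) | COc1cc(C=O)ccc1OCc1ccccc1 | starting material
6 | lithium enolate of 4 (not isolated) | [Li]OC(OCC)=COc1c(OC)cc(C2(C)OCCO2)cc1OC | intermediate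
7 | lithium aldolate from 6 and 5 (not isolated, both diastereomers, racemic) | [Li]OC(c1ccc(OCc2ccccc2)c(OC)c1)C(Oc1c(OC)cc(C2(C)OCCO2)cc1OC)C(=O)OCC | intermediate
8 | ethyl 3-acetoxy-3-[4-(benzyloxy)-3-methoxyphenyl]-2-[2,6-dimethoxy-4-(2-methyl-1,3-dioxolan-2-yl)phenoxy]propanoate (both diastereomers, racemic) | CCOC(=O)C(Oc1c(OC)cc(C2(C)OCCO2)cc1OC)C(OC(C)=O)c1ccc(OCc2ccccc2)c(OC)c1 | intermediate
9 | ethyl (Z)-3-[4-(benzyloxy)-3-methoxyphenyl]-2-[2,6-dimethoxy-4-(2-methyl-1,3-dioxolan-2-yl)phenoxy]prop-2-enoate | COc1cc(/C=C(/C(=O)OCC)Oc2c(OC)cc(C3(C)OCCO3)cc2OC)ccc1OCc1ccccc1 | intermediate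
10 | (Z)-3-[4-(benzyloxy)-3-methoxyphenyl]-2-[2,6-dimethoxy-4-(2-methyl-1,3-dioxolan-2-yl)phenoxy]prop-2-en-1-ol | COc1cc(/C=C(/CO)Oc2c(OC)cc(C3(C)OCCO3)cc2OC)ccc1OCc1ccccc1 | intermediate
11 | chlorodiphenylsilane | Cl[SiH](c1ccccc1)c1ccccc1 | starting material
12 | (Z)-2-aryloxy-3-arylallyl diphenylsilyl ether (key-step precursor) | COc1cc(/C=C(/CO[SiH](c2ccccc2)c2ccccc2)Oc2c(OC)cc(C3(C)OCCO3)cc2OC)ccc1OCc1ccccc1 | intermediate
13 | (3R,4S)-3-[4-(benzyloxy)-3-methoxyphenyl]-4-[2,6-dimethoxy-4-(2-methyl-1,3-dioxolan-2-yl)phenoxy]-2,2-diphenyl-1,2-oxasilolane | COc1cc([C@@H]2[C@@H](Oc3c(OC)cc(C4(C)OCCO4)cc3OC)CO[Si]2(c2ccccc2)c2ccccc2)ccc1OCc1ccccc1 | intermediate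
14 | (1R,2S)-1-[4-(benzyloxy)-3-methoxyphenyl]-2-[2,6-dimethoxy-4-(2-methyl-1,3-dioxolan-2-yl)phenoxy]propane-1,3-diol | COc1cc([C@@H](O)[C@H](CO)Oc2c(OC)cc(C3(C)OCCO3)cc2OC)ccc1OCc1ccccc1 | intermediate
15 | 1-(4-{[(1R,2S)-1-[4-(benzyloxy)-3-methoxyphenyl]-1,3-dihydroxypropan-2-yl]oxy}-3,5-dimethoxyphenyl)ethan-1-one | COc1cc([C@@H](O)[C@H](CO)Oc2c(OC)cc(C(C)=O)cc2OC)ccc1OCc1ccccc1 | intermediate
16 | 1-(4-{[(1R,2S)-1,3-dihydroxy-1-(4-hydroxy-3-methoxyphenyl)propan-2-yl]oxy}-3,5-dimethoxyphenyl)ethan-1-one (CNP0242981.1) | COc1cc([C@@H](O)[C@H](CO)Oc2c(OC)cc(C(C)=O)cc2OC)ccc1O | target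

**Total step count:** 10. **Longest linear sequence:** 10 steps (1 to 16); 2, 5 and 11 enter as bought materials.

**Steps most likely to fail**

**1. Step 7 (the labelled step).**
- The crowded trisubstituted enol ether may bind rhodium too weakly for insertion, so that the Si–H bond is used up in side reactions.
- Reversible hydride insertion may scramble the alkene geometry and erode the erythro relationship.
- Face selection may be poor.
- Aryloxide may be expelled from a benzylic rhodium alkyl.

The fallback uses known chemistry and replaces catalysis with auxiliary control. It sets out from 4 and 5 and comes back to the route at 15.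
- LiOH in THF/H2O, with acidification only to pH 4 (citric acid), converts 4 into 2-[2,6-dimethoxy-4-(2-methyl-1,3-dioxolan-2-yl)phenoxy]acetic acid F1.
- Activation with pivaloyl chloride/Et3N and reaction with the lithium salt of (R)-4-benzyl-1,3-oxazolidin-2-one gives the N-(aryloxyacetyl)oxazolidinone F2.
- An Evans syn aldol reaction (Bu2BOTf, iPr2NEt, CH2Cl2, −78 to 0 °C, then 5) gives the (2R,3S)-syn aldol imide F3.
- LiBH4 in THF removes the auxiliary reductively to give the threo-(7S,8S)-diol F4.
- TBSCl/imidazole silylates the primary O9 to give the threo 9-O-TBS ether F5.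
- A Mitsunobu reaction (4-nitrobenzoic acid, PPh3, DIAD, THF) inverts C7 to give the erythro-(7R,8S) 4-nitrobenzoate F6.
- K2CO3/MeOH frees the erythro 9-O-TBS alcohol F7.
- The aqueous HCl/THF of step 9 then removes silyl ether and ketal together to give 15.

C8 is fixed by the auxiliary. Any leakage of the Mitsunobu step through a benzylic cation would therefore give a separable diastereomer, not the enantiomer.

**2. Step 8.** Three Si–C bonds on the hindered diphenylsilicon must be oxidised. During the long exposure, β-elimination of aryloxide from the pentacoordinate silicate, or protodesilylation at benzylic C7, may outrun the carbon-to-oxygen migration.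

The fallback changes the silicon tether rather than the oxidant. It sets out from 10 and comes back at 14.
- 1,1,3,3-Tetramethyldisilazane (neat, rt, volatiles removed in vacuo, salt-free) gives the (Z)-allyl dimethylsilyl ether F8.
- The rhodium/BINAP cyclisation of step 7, its ligand enantiomer chosen for the drawn configuration, gives the (3R,4S)-2,2-dimethyl-1,2-oxasilolane F9.
- H2O2/KHCO3 at 0 °C to rt then gives 14.

The silicon of F9 is less hindered, has no aryl groups to be cleaved, and belongs to the class for which peroxide oxidation beside a β-alkoxy group is established.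

**3. Step 4.** Geometric control in the elimination may be incomplete and the isomers may separate poorly, which would carry over into an erythro/threo mixture.

The fallback is a thermodynamically controlled condensation through a crystalline acid. It sets out from 4 and 5 and comes back at 9.
- The acid F1 (LiOH on 4 as above) is condensed with 5 in a Perkin condensation (Ac2O, excess Et3N, 90 °C, the amine buffer protecting the ketal). This gives (Z)-3-[4-(benzyloxy)-3-methoxyphenyl]-2-[2,6-dimethoxy-4-(2-methyl-1,3-dioxolan-2-yl)phenoxy]prop-2-enoic acid F10.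
- F10 is brought to geometric purity by recrystallisation.
- O-Alkylation with EtI/K2CO3 in DMF gives 9.

**Further compounds**
F1 | step 7 | 2-[2,6-dimethoxy-4-(2-methyl-1,3-dioxolan-2-yl)phenoxy]acetic acid | OC(=O)COc1c(OC)cc(C2(C)OCCO2)cc1OC
F2 | step 7 | (R)-4-benzyl-3-{2-[2,6-dimethoxy-4-(2-methyl-1,3-dioxolan-2-yl)phenoxy]acetyl}-1,3-oxazolidin-2-one | O=C(COc1c(OC)cc(C2(C)OCCO2)cc1OC)N1[C@H](Cc2ccccc2)COC1=O
F3 | step 7 | (R)-4-benzyl-3-{(2R,3S)-3-[4-(benzyloxy)-3-methoxyphenyl]-2-[2,6-dimethoxy-4-(2-methyl-1,3-dioxolan-2-yl)phenoxy]-3-hydroxypropanoyl}-1,3-oxazolidin-2-one | COc1cc([C@H](O)[C@H](C(=O)N2[C@H](Cc3ccccc3)COC2=O)Oc2c(OC)cc(C3(C)OCCO3)cc2OC)ccc1OCc1ccccc1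
F4 | step 7 | (1S,2S)-1-[4-(benzyloxy)-3-methoxyphenyl]-2-[2,6-dimethoxy-4-(2-methyl-1,3-dioxolan-2-yl)phenoxy]propane-1,3-diol (threo) | COc1cc([C@H](O)[C@H](CO)Oc2c(OC)cc(C3(C)OCCO3)cc2OC)ccc1OCc1ccccc1
F5 | step 7 | (1S,2S)-1-[4-(benzyloxy)-3-methoxyphenyl]-3-(tert-butyldimethylsilyloxy)-2-[2,6-dimethoxy-4-(2-methyl-1,3-dioxolan-2-yl)phenoxy]propan-1-ol | COc1cc([C@H](O)[C@H](CO[Si](C)(C)C(C)(C)C)Oc2c(OC)cc(C3(C)OCCO3)cc2OC)ccc1OCc1ccccc1
F6 | step 7 | (1R,2S)-1-[4-(benzyloxy)-3-methoxyphenyl]-3-(tert-butyldimethylsilyloxy)-2-[2,6-dimethoxy-4-(2-methyl-1,3-dioxolan-2-yl)phenoxy]propyl 4-nitrobenzoate | COc1cc([C@@H](OC(=O)c2ccc(cc2)[N+](=O)[O-])[C@H](CO[Si](C)(C)C(C)(C)C)Oc2c(OC)cc(C3(C)OCCO3)cc2OC)ccc1OCc1ccccc1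
F7 | step 7 | (1R,2S)-1-[4-(benzyloxy)-3-methoxyphenyl]-3-(tert-butyldimethylsilyloxy)-2-[2,6-dimethoxy-4-(2-methyl-1,3-dioxolan-2-yl)phenoxy]propan-1-ol | COc1cc([C@@H](O)[C@H](CO[Si](C)(C)C(C)(C)C)Oc2c(OC)cc(C3(C)OCCO3)cc2OC)ccc1OCc1ccccc1
F8 | step 8 | (Z)-3-[4-(benzyloxy)-3-methoxyphenyl]-2-[2,6-dimethoxy-4-(2-methyl-1,3-dioxolan-2-yl)phenoxy]prop-2-en-1-yl dimethylsilyl ether | COc1cc(/C=C(/CO[SiH](C)C)Oc2c(OC)cc(C3(C)OCCO3)cc2OC)ccc1OCc1ccccc1
F9 | step 8 | (3R,4S)-3-[4-(benzyloxy)-3-methoxyphenyl]-4-[2,6-dimethoxy-4-(2-methyl-1,3-dioxolan-2-yl)phenoxy]-2,2-dimethyl-1,2-oxasilolane | COc1cc([C@@H]2[C@@H](Oc3c(OC)cc(C4(C)OCCO4)cc3OC)CO[Si]2(C)C)ccc1OCc1ccccc1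
F10 | step 4 | (Z)-3-[4-(benzyloxy)-3-methoxyphenyl]-2-[2,6-dimethoxy-4-(2-methyl-1,3-dioxolan-2-yl)phenoxy]prop-2-enoic acid | COc1cc(/C=C(/C(=O)O)Oc2c(OC)cc(C3(C)OCCO3)cc2OC)ccc1OCc1ccccc1
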